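(All runs are calculated from invented constants; the scatter is artificial.)

The time of reading, 2.5 h, was what each new flask, winter and spring, had to spend, so I counted hours and followed the fraction of electrophile left, not the product made.

| setting | Friday's | Saturday's | winter | spring |
|---|---|---|---|---|
| electrophile | 0.047 M | 0.13 M | 0.21 M | 0.080 M |
| free base | 0.42 M | 0.42 M | 0.420 M | 0.420 M |
| gas | 6.7 mM (held) | 6.7 mM (held) | 6.7 mM (held) | 6.7 mM (held) |
| remark | run made earlier | run made earlier |  |  |
| time |  |  | 2.5 h | 2.5 h |

| run | time / h | product / % | electrophile / % |
|---|---|---|---|
| Friday's | 0.500 | 45.5 | 54.7 |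
| Friday's | 1.00 | 74.6 | 25.4 |
| Friday's | 1.50 | 89.9 | 10.3 |
| Friday's | 2.00 | 96.6 | 3.9 |
| Friday's | 2.50 | 98.5 | 1.6 |
| Saturday's | 0.200 | 11.0 | 89.3 |
| Saturday's | 0.417 | 23.3 | 76.2 |
| Saturday's | 0.667 | 35.7 | 64.4 |
| Saturday's | 1.33 | 65.0 | 35.3 |
| Saturday's | 2.50 | 93.6 | 4.9 |

(each reading ± 0.5 percentage points)

- the earlier runs were read with a standard deviation of 0.5 percentage points
- at the start none of the gas is in solution

- which of the two ends with the higher amount of product, in percent of the electrophile charged ("neither" if they lie within 2 percentage points) (winter / spring / neither)
- product at the end, in percent of the electrophile charged, winter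
- product at the end, in percent of the electrophile charged, spring

Product and electrophile summed to 100% at 1.00 h in Friday's run, so I took product as the charge minus the electrophile left. Saturday's run, richer in electrophile, went at a steady pace, while Friday's fell away like a pseudo-first-order decay, so I let two costs in time add up:

time = a · ln([electrophile]start / [electrophile]) + ([electrophile]start − [electrophile]) / v

One reading from each run gave the logarithm and the amount reacted:

Friday's, at 1.00 h: 1.37 and 0.0351 M

Saturday's, at 1.33 h: 1.04 and 0.0841 M

Solving the pair gave v = 0.101 M h⁻¹, the steady rate of electrophile loss read from these two readings, which I call the ceiling rate, and a = 0.476 h. For Friday's reading at 2.00 h the rule asks 1.99 h. In Saturday's run at 2.50 h the two readings sum to 98.5%, so I took the fraction left from the product reading, and the rule asks 2.52 h.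

I tried a fraction left of 0.200 for winter and 0.0250 for spring:

winter: 2.43 h

spring: 2.53 h

Those round trials were the weak link, so I reforged them, dividing each gap to 2.5 h by the cost of a further unit of fraction, a/f + [electrophile]start/v:

winter: left 0.185, product 81.5%

spring: left 0.0265, product 97.3%

The forecast, reading “gas uptake limiting at high electrophile”, took a maximum rate of 0.13 M/h where I took a ceiling rate of 0.101 M h⁻¹. It named spring, with winter at 87.5% (83% to 91.5%) and spring at 97.4% (96% to 98.5%), so on winter my number differs from it.

The simulation gave 82.0% for winter and 97.5% for spring, so spring ended higher.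

    electrophile + nucleophile → acid set free + product (k = 5.50 M⁻¹ min⁻¹)
    nucleophile + acid set free ⇌ protonated nucleophile, settled at all times (K = 9900 M⁻¹)
    acid set free + free base ⇌ salt of the base, settled at all times (K = 10.0 M⁻¹)
    gas ⇌ nucleophile, rate k4*(csat - [nucleophile]) (kL = 0.470 min⁻¹)

In winter, with the other concentrations as charged, the reaction with electrophile halves nucleophile in 0.60 min, faster than the crossing of gas closes half its gap, which takes 1.47 min, and at 1.25 h nucleophile stood at 0.00194 M against a saturation of 6.7 mM. With the ceiling rate of 0.101 M h⁻¹, the rule asks 2.52 h for winter's 18% of electrophile left, and for a neighbour of spring charged with 0.14 M of electrophile, which kept 7.6%, it asks 2.51 h against its 2.50 h.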